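**Plan**

- Retrosynthesis: the O5 and O4 acyl bonds are cut first, the C3 acetate is traced back to a C3/C4 oxirane, and the cyclohexene is then cut across C6–C1 and C3–C4 into a C1–C3 crotonate and a C4–C6 2-alkoxyacrolein.
- Forward: a crotyl sulfonium ylide and 2-(4-methoxybenzyloxy)acrolein are joined in one pot (Michael addition at C6, ylide addition to the C4 aldehyde, oxirane closure). This makes the carbocycle, the C1=C2 enoate and the C3/C4 oxirane together; the oxirane is then opened and the esters are put on one at a time.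
- Enabling feature: ring atoms C1–C3 are a but-2-enoate whose C3 can carry a sulfonium group (donor at C1 and C3). C4–C6 carry oxygen on C4 and C5 but not on C6, which is a 2-oxyacrolein (acceptor at C6 and C4). The cis C3–O/C4–O pair can start as one oxirane oxygen, the former aldehyde oxygen.
- Stereochemistry: C3 and C4 come from the chiral sulfide; C5 is selected from the epimerisable aldehyde during ring closure (oxirane trans to the ether); the C3 acetate enters with net retention by double inversion; the side-chain centres come from the two enantiopure acids.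
- The three ring oxygens are distinguished by origin: O5 enters as an ether, O4 as the aldehyde oxygen, O3 as acetate.

Key step: step 3

Assumption: the face selection that the ylides of this sulfide show toward free aldehydes is taken to carry over to the ring-closing addition of step 3, and compounds 4 and 16 are taken to be purchasable.

Step 1
Reactants: 1 methyl (E)-4-bromobut-2-enoate; 2 (1R,4R,5R)-4,7,7-trimethyl-6-thiabicyclo[3.2.1]octane (isothiocineole, the enantiomer derived from (R)-limonene)
Product: 3 (1R,4R,5R,6R)-6-[(E)-4-methoxy-4-oxobut-2-en-1-yl]-4,7,7-trimethyl-6-thiabicyclo[3.2.1]octan-6-ium tetrafluoroborate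
Conditions: NaBF4, CH2Cl2/H2O, rt
Reagents that add atoms: sodium tetrafluoroborate, [Na+].F[B-](F)(F)F
Why: SN2 S-alkylation of the sulfide by the primary allylic bromide on the less hindered exo lone pair, with exchange of bromide for non-nucleophilic tetrafluoroborate so that the salt does not revert, should give one diastereomer at sulfur.

Step 2
Reactants: 4 2-[(4-methoxybenzyl)oxy]acetaldehyde; 5 formaldehyde (as 37% aqueous solution)
Product: 6 2-[(4-methoxybenzyl)oxy]prop-2-enal
Conditions: pyrrolidine (cat.), EtCO2H (cat.), i-PrOH, 45 °C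
Reagents that add atoms: none
Why: amine-catalysed Mannich condensation and elimination (α-methylenation of an aldehyde) installs the CH2 that becomes C6; no stereocentre is formed.

Step 3
Reactants: 3 sulfonium salt; 6 enal
Product: 10 methyl (1R,5R,6S)-5-[(4-methoxybenzyl)oxy]-7-oxabicyclo[4.1.0]hept-2-ene-3-carboxylate, via sulfonium ylide 7 (not isolated), via aldehyde-tethered ylide 8 (not isolated), via anti betaine 9 (not isolated)
Conditions: Cs2CO3, CH2Cl2, −20 °C → rt, slow addition of 6
Reagents that add atoms: none
Why: Proposed new method: Cs2CO3 deprotonates 3 to the ester-conjugated allyl ylide 7, whose ester α-carbon (C1) adds 1,4 to the unsubstituted β-carbon (C6) of 6, and proton transfer from C1 to the enolate gives the aldehyde-tethered ylide 8. The sulfur-bearing carbon (C3) of 8 then adds to the C4 aldehyde in a 6-exo-trig closure of the carbocycle to betaine 9, and the alkoxide displaces the sulfide in a 3-exo-tet closure of the oxirane, setting 2 free. The closest known reaction type is the tandem Michael addition/ylide epoxidation of crotonate-derived sulfonium ylides with enones to cyclohexadiene monoepoxides, whose phosphorus counterpart (Michael addition/intramolecular Wittig reaction) is established for enals; new here are the α-alkoxy enal as acceptor and a chiral sulfide as the source of absolute configuration. C3 is controlled by the sulfonium group (vinyl residue anti to the gem-dimethyl carbon, whose exo methyl blocks one ylide face), and C4 follows from C3 because only the betaine with sulfonium and alkoxide anti can close, which makes the ring fusion cis. C5 is an epimerisable α-alkoxy aldehyde centre in 8 and should be selected during closure: the arrangement with the C5–O bond anti to the aldehyde C=O (both pseudoaxial, dipoles opposed) leads straight to the anti betaine and to the oxirane trans to the ether. The step needs 1,4- before 1,2-addition and reaction at the γ- and not the α-carbon of the ylide; the stabilised ylide should add to the free aldehyde only reversibly and unproductively, and slow addition of 6 keeps the free enal scarce once 8 has formed.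

Step 4
Reactants: 10 vinyl oxirane; 11 acetic acid
Product: 12 methyl (3R,4S,5R)-3-acetoxy-4-hydroxy-5-[(4-methoxybenzyl)oxy]cyclohex-1-ene-1-carboxylate
Conditions: Pd(PPh3)4 (cat., zerovalent palladium), AcOH, THF, 0 °C
Reagents that add atoms: none
Why: Tsuji–Trost opening of a γ,δ-epoxy enoate: the metal ionises the allylic C3–O bond anti to oxygen and acetate attacks the allyl terminus remote from the ester (C3, keeping the enoate conjugated) anti to the metal, so double inversion should place the acetate cis to the C4 hydroxyl with C3 retained.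

Step 5
Reactants: 12 hydroxy acetate; 13 (R)-2-methylbutanoic acid
Product: 14 methyl (3R,4S,5R)-3-acetoxy-5-[(4-methoxybenzyl)oxy]-4-{[(2R)-2-methylbutanoyl]oxy}cyclohex-1-ene-1-carboxylate
Conditions: DIC, DMAP (cat.), CH2Cl2, 0 °C
Reagents that add atoms: none
Why: Steglich esterification of the equatorial C4 hydroxyl, run cold with catalytic DMAP so that acylation outruns acetyl migration from O3 and epimerisation of the acid α-centre.

Step 6
Reactants: 14 PMB ether
Product: 15 methyl (3R,4S,5R)-3-acetoxy-5-hydroxy-4-{[(2R)-2-methylbutanoyl]oxy}cyclohex-1-ene-1-carboxylate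
Conditions: DDQ, CH2Cl2/pH 7 buffer, 0 °C → rt
Reagents that add atoms: none
Why: oxidative cleavage of the 4-methoxybenzyl ether (benzylic hydride abstraction, then hydrolysis of the oxocarbenium ion) under neutral conditions should leave the enoate, the allylic acetate and the C4 ester untouched.

Step 7
Reactants: 15 alcohol; 16 (S)-3-methylpentanoic acid
Product: 17 methyl (3R,4S,5R)-3-acetoxy-4-{[(2R)-2-methylbutanoyl]oxy}-5-{[(3S)-3-methylpentanoyl]oxy}cyclohex-1-ene-1-carboxylate
Conditions: DIC, DMAP (cat.), CH2Cl2, 0 °C → rt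
Reagents that add atoms: none
Why: Steglich esterification of the remaining equatorial C5 hydroxyl; the acid carries its stereocentre at the β-carbon, so it cannot epimerise.

**Compound list**

1 | methyl (E)-4-bromobut-2-enoate | COC(=O)/C=C/CBr | starting material
2 | (1R,4R,5R)-4,7,7-trimethyl-6-thiabicyclo[3.2.1]octane (isothiocineole) | C[C@@H]1CC[C@@H]2C[C@H]1SC2(C)C | starting material
3 | (1R,4R,5R,6R)-6-[(E)-4-methoxy-4-oxobut-2-en-1-yl]-4,7,7-trimethyl-6-thiabicyclo[3.2.1]octan-6-ium tetrafluoroborate | C[C@@H]1CC[C@@H]2C[C@H]1[S@@+](C/C=C/C(=O)OC)C2(C)C.F[B-](F)(F)F | intermediate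
4 | 2-[(4-methoxybenzyl)oxy]acetaldehyde | COc1ccc(COCC=O)cc1 | starting material
5 | formaldehyde | C=O | starting material
6 | 2-[(4-methoxybenzyl)oxy]prop-2-enal | COc1ccc(COC(=C)C=O)cc1 | intermediate
7 | sulfonium ylide of 3 (carbanion on the sulfur-bearing carbon, conjugated to the E-enoate) | C[C@@H]1CC[C@@H]2C[C@H]1[S@@+]([CH-]/C=C/C(=O)OC)C2(C)C | intermediate
8 | aldehyde-tethered ylide: methyl (2E)-but-2-enoate bearing the sulfonium ylide at C4 and a (2R)-2-[(4-methoxybenzyl)oxy]-3-oxopropyl group at C2 (drawn as the C5 epimer that cyclises) | C[C@@H]1CC[C@@H]2C[C@H]1[S@@+]([CH-]/C=C(\C[C@@H](OCc1ccc(OC)cc1)C=O)C(=O)OC)C2(C)C | intermediate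
9 | anti betaine: methyl (3S,4S,5R)-5-[(4-methoxybenzyl)oxy]-4-oxido-3-(isothiocineol-6-ium-6-yl)cyclohex-1-ene-1-carboxylate (sulfonium and alkoxide trans) | C[C@@H]1CC[C@@H]2C[C@H]1[S@@+]([C@H]3C=C(C(=O)OC)C[C@@H](OCc4ccc(OC)cc4)[C@@H]3[O-])C2(C)C | intermediate
10 | methyl (1R,5R,6S)-5-[(4-methoxybenzyl)oxy]-7-oxabicyclo[4.1.0]hept-2-ene-3-carboxylate | COc1ccc(CO[C@@H]2CC(C(=O)OC)=C[C@@H](O3)[C@H]23)cc1 | intermediate
11 | acetic acid | CC(=O)O | starting material
12 | methyl (3R,4S,5R)-3-acetoxy-4-hydroxy-5-[(4-methoxybenzyl)oxy]cyclohex-1-ene-1-carboxylate | COc1ccc(CO[C@@H]2CC(C(=O)OC)=C[C@@H](OC(C)=O)[C@H]2O)cc1 | intermediate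
13 | (R)-2-methylbutanoic acid | CC[C@@H](C)C(=O)O | starting material
14 | methyl (3R,4S,5R)-3-acetoxy-5-[(4-methoxybenzyl)oxy]-4-{[(2R)-2-methylbutanoyl]oxy}cyclohex-1-ene-1-carboxylate | COc1ccc(CO[C@@H]2CC(C(=O)OC)=C[C@@H](OC(C)=O)[C@H]2OC(=O)[C@H](C)CC)cc1 | intermediate
15 | methyl (3R,4S,5R)-3-acetoxy-5-hydroxy-4-{[(2R)-2-methylbutanoyl]oxy}cyclohex-1-ene-1-carboxylate | O[C@@H]1CC(C(=O)OC)=C[C@@H](OC(C)=O)[C@H]1OC(=O)[C@H](C)CC | intermediate
16 | (S)-3-methylpentanoic acid | CC[C@H](C)CC(=O)O | starting material
17 | methyl (3R,4S,5R)-3-acetoxy-4-{[(2R)-2-methylbutanoyl]oxy}-5-{[(3S)-3-methylpentanoyl]oxy}cyclohex-1-ene-1-carboxylate | CC[C@H](C)CC(=O)O[C@@H]1CC(C(=O)OC)=C[C@@H](OC(C)=O)[C@H]1OC(=O)[C@H](C)CC | target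

Total steps: 7. Longest linear sequence: 6 (step 1 or step 2, then steps 3 to 7).

**Steps most likely to fail**

Step 3. Several processes could defeat the annulation:
- 1,2-addition of the ylide to the aldehyde of 6, or reaction through the sulfur-bearing carbon leading to cyclopropanation.
- Closure with the oxirane cis to the C5 ether.
- Face selection by the sulfide that is weak or opposite to the model.
- Base-induced isomerisation of the vinyl oxirane followed by aromatisation.

The fallback sets out from 1 and 6 and comes back at 10, using known reactions. Bromide 1 is heated with PPh3 to give [(E)-4-methoxy-4-oxobut-2-en-1-yl]triphenylphosphonium bromide F1. With K2CO3 in CH2Cl2/H2O, F1 and 6 undergo Michael addition and intramolecular Wittig reaction to racemic methyl 5-[(4-methoxybenzyl)oxy]cyclohexa-1,3-diene-1-carboxylate F2. Jacobsen epoxidation of F2 follows, with the (R,R)-salen manganese chloride complex [(salen)MnCl, salen = N,N'-bis(3,5-di-tert-butylsalicylidene)cyclohexane-1,2-diamine dianion, trivalent manganese], NaOCl and 4-phenylpyridine N-oxide in CH2Cl2 at 0 °C. It should oxidise the electron-richer C3=C4 bond on the catalyst-chosen face whatever the C5 configuration. The (5R)-diene then gives 10 and the (5S)-diene gives the cis diastereomer methyl (1R,5S,6S)-5-[(4-methoxybenzyl)oxy]-7-oxabicyclo[4.1.0]hept-2-ene-3-carboxylate F3, which is removed by chromatography.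

Step 4. Acetate may attack C1 instead of C3. The cis relation may be lost through re-ionisation of the allylic acetate and inner-sphere return. The allyl intermediate may undergo β-hydride elimination and aromatise.

The fallback sets out from 10 and comes back at 12, delivering oxygen to C3 intramolecularly. Pd(PPh3)4 (zerovalent palladium) under CO2 in THF should convert 10 into the cis-fused carbonate methyl (3R,4S,5R)-3,4-(carbonyldioxy)-5-[(4-methoxybenzyl)oxy]cyclohex-1-ene-1-carboxylate F4; the carbonate formed on the C4 alkoxide closes onto C3 and fixes both regiochemistry and cis geometry. K2CO3 in MeOH gives the diol methyl (3R,4R,5R)-3,4-dihydroxy-5-[(4-methoxybenzyl)oxy]cyclohex-1-ene-1-carboxylate F5. MeC(OMe)3 with catalytic camphorsulfonic acid gives the cyclic orthoester methyl (3R,4S,5R)-3,4-[(1-methoxyethylidene)dioxy]-5-[(4-methoxybenzyl)oxy]cyclohex-1-ene-1-carboxylate F6. Its hydrolysis in aqueous AcOH should open to the axial (C3) acetate 12.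

Step 6. The 2-methylbutanoyl group may migrate from O4 to the freed O5, or the acetate may move on from O3, during or after ether cleavage; step 7 would then give regioisomeric triesters. DDQ may also oxidise allylic positions.

The fallback sets out from 10 and comes back at 17, with the order of events changed so that the ether is removed before any ester is present. DDQ on 10 gives methyl (1R,5R,6S)-5-hydroxy-7-oxabicyclo[4.1.0]hept-2-ene-3-carboxylate F7. Steglich esterification with 16 gives methyl (1R,5R,6S)-5-{[(3S)-3-methylpentanoyl]oxy}-7-oxabicyclo[4.1.0]hept-2-ene-3-carboxylate F8. The Pd(PPh3)4/AcOH opening of step 4 then gives methyl (3R,4S,5R)-3-acetoxy-4-hydroxy-5-{[(3S)-3-methylpentanoyl]oxy}cyclohex-1-ene-1-carboxylate F9. Steglich esterification of F9 with 13 gives 17.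

**Further compounds**

F1 | step 3 | [(E)-4-methoxy-4-oxobut-2-en-1-yl]triphenylphosphonium bromide | COC(=O)/C=C/C[P+](c1ccccc1)(c1ccccc1)c1ccccc1.[Br-]
F2 | step 3 | methyl 5-[(4-methoxybenzyl)oxy]cyclohexa-1,3-diene-1-carboxylate (racemic) | COc1ccc(COC2CC(C(=O)OC)=CC=C2)cc1
F3 | step 3 | methyl (1R,5S,6S)-5-[(4-methoxybenzyl)oxy]-7-oxabicyclo[4.1.0]hept-2-ene-3-carboxylate | COc1ccc(CO[C@H]2CC(C(=O)OC)=C[C@@H](O3)[C@H]23)cc1
F4 | step 4 | methyl (3R,4S,5R)-3,4-(carbonyldioxy)-5-[(4-methoxybenzyl)oxy]cyclohex-1-ene-1-carboxylate | COc1ccc(CO[C@@H]2CC(C(=O)OC)=C[C@H]3OC(=O)O[C@@H]23)cc1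
F5 | step 4 | methyl (3R,4R,5R)-3,4-dihydroxy-5-[(4-methoxybenzyl)oxy]cyclohex-1-ene-1-carboxylate | COc1ccc(CO[C@@H]2CC(C(=O)OC)=C[C@@H](O)[C@H]2O)cc1
F6 | step 4 | methyl (3R,4S,5R)-3,4-[(1-methoxyethylidene)dioxy]-5-[(4-methoxybenzyl)oxy]cyclohex-1-ene-1-carboxylate (mixture at the orthoester carbon) | COc1ccc(CO[C@@H]2CC(C(=O)OC)=C[C@H]3OC(C)(OC)O[C@@H]23)cc1
F7 | step 6 | methyl (1R,5R,6S)-5-hydroxy-7-oxabicyclo[4.1.0]hept-2-ene-3-carboxylate | O[C@@H]1CC(C(=O)OC)=C[C@@H](O2)[C@H]12
F8 | step 6 | methyl (1R,5R,6S)-5-{[(3S)-3-methylpentanoyl]oxy}-7-oxabicyclo[4.1.0]hept-2-ene-3-carboxylate | CC[C@H](C)CC(=O)O[C@@H]1CC(C(=O)OC)=C[C@@H](O2)[C@H]12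
F9 | step 6 | methyl (3R,4S,5R)-3-acetoxy-4-hydroxy-5-{[(3S)-3-methylpentanoyl]oxy}cyclohex-1-ene-1-carboxylate | CC[C@H](C)CC(=O)O[C@@H]1CC(C(=O)OC)=C[C@@H](OC(C)=O)[C@H]1O
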